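**Plan**

- Numbering is that of the eudesmanes: ring A = C1–C5 and C10, ring B = C5–C10, C14 = methyl on C10, C15 = methylene carbon on C4; β is the face of C14. The intermediates are named as decalins with this numbering.
- Enabling feature: with carbonyls at C4 and C7, C4–C5–C6–C7 is a 1,4-dicarbonyl array, and quaternary C10 is the para carbon of a symmetrical 4,4-disubstituted cyclohexa-2,5-dienone that is ring B. Ring A can therefore be closed by conjugate acylation of one of two enantiotopic enone arms.
- Retrosynthetic cuts, in order: the ester C–O bond at O6; C4=C15; the C6–O and C7–C11 bonds (both traced back to the C7 ketone through the triflate of its cross-conjugated enolate); C4–C5 (ring A); C3–C4 (hydroformylation); C1–C10 (dearomatising allylation).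
- Forward: ring B is present from step 1 as the dienone from p-cresol; ring A closes onto it in the intramolecular Stetter reaction; ring B is then taken from the enone to the trans-2-isopropylcyclohexanol pattern; C4 becomes the methylene; the p-coumaroyl unit is joined last.
- Stereochemistry: C10 from the chiral carbene's choice between the two enone arms; C5 is formed cis by the tether and then equilibrated to the trans fusion; C6 and C7 are set together by syn hydroboration of the C6=C7 alkene on the face away from C14; the ester is formed at oxygen, with retention at C6.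

Key step: step 3

Assumption: the (5aS,10bR) antipode of the triazolium salt is taken to give the (10R) series; if the sense proves the reverse, the (5aR,10bS) salt from the other commercial enantiomer of cis-1-amino-2-indanol is used and nothing else changes.

**Route**

Step 1
Reactants: 1 p-cresol; 2 allyltrimethylsilane
Product: 3 4-allyl-4-methylcyclohexa-2,5-dien-1-one
Conditions: PhI(OAc)2 (1.1 equiv), 2 (5 equiv), (CF3)2CHOH, −10 °C
Reagents that add atoms: none
Why: Oxidation of the phenol by PhI(OAc)2 (trivalent iodine) in the poorly nucleophilic fluoroalcohol should give a phenoxenium-type species that the allylsilane captures at the methyl-bearing para carbon with loss of the silyl group (oxidative Hosomi–Sakurai allylation), which gives the achiral dienone and creates no stereocentre.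

Step 2
Reactants: 3 4-allyl-4-methylcyclohexa-2,5-dien-1-one
Product: 4 4-(1-methyl-4-oxocyclohexa-2,5-dien-1-yl)butanal
Conditions: Rh(acac)(CO)2 (1 mol %), 4,5-bis(diphenylphosphino)-9,9-dimethylxanthene (2 mol %), CO/H2 (1:1, 10 bar), PhMe, 60 °C
Reagents that add atoms: carbon monoxide, [C-]#[O+]
Why: Rhodium-catalysed hydroformylation with a wide-bite-angle diphosphine should place the formyl group on the terminal carbon of the monosubstituted alkene, whose neopentyl-type surroundings further disfavour the branched aldehyde, while the electron-poor disubstituted dienone alkenes react much more slowly; no stereocentre is formed.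

Step 3
Reactants: 4 4-(1-methyl-4-oxocyclohexa-2,5-dien-1-yl)butanal
Product: 5 (5S,10R)-10-methyldecal-8-ene-4,7-dione (cis-fused; H5 and C14 both β)
Conditions: (5aS,10bR)-2-(pentafluorophenyl)-5a,10b-dihydro-4H,6H-indeno[2,1-b][1,2,4]triazolo[4,3-d][1,4]oxazin-2-ium tetrafluoroborate (20 mol %), KN(SiMe3)2 (18 mol %), PhMe, 23 °C
Reagents that add atoms: none
Why: The carbene freed from the triazolium salt adds to the C4 aldehyde, proton transfer gives the nucleophilic enaminol, this adds through C4 to C5 of one enone arm, and loss of the carbene from the adduct leaves the C4 ketone. The closest known reaction type is the triazolium-catalysed asymmetric intramolecular Stetter desymmetrisation of 4,4-disubstituted cyclohexadienones, established for five-membered and oxygen-tethered closures and used here with an all-carbon tether one atom longer. Ring A closes in a 6-exo-trig conjugate addition, helped by the quaternary carbon at the origin of the tether. C10 becomes a stereocentre only through the choice between the two enantiotopic enone arms, which the chiral pocket of the aminoindanol-derived carbene makes (catalyst control), whereas C5 is fixed relative to C10 by the tether, which can reach only the face of the dienone that carries it, so the fusion is cis. The step needs enantiotopic-group selectivity and a preference for conjugate addition over aldol and benzoin reactions of the enolisable aldehyde; the symmetry of the dienone makes the first purely a matter of the catalyst, and the closeness of the tethered acceptor together with base kept below the amount of azolium salt secures the second.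

Step 4
Reactants: 5 (5S,10R)-10-methyldecal-8-ene-4,7-dione
Product: 6 (5R,10R)-10-methyldecal-8-ene-4,7-dione (trans-fused; H5 α)
Conditions: 1,8-diazabicyclo[5.4.0]undec-7-ene (0.2 equiv), PhMe, 40 °C; chromatography, cis isomer returned to the equilibration
Reagents that add atoms: none
Why: Base-mediated epimerisation through the C4 enolate can invert only C5, because C10 is quaternary, and should populate the trans-fused isomer with the C4–C5 bond equatorial on ring B, as in classical isomerisations of cis-fused angularly methylated decalindiones; this isomer is separated and the remaining cis isomer is equilibrated again.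

Step 5
Reactants: 6 (5R,10R)-10-methyldecal-8-ene-4,7-dione
Product: 7 (5R,10R)-4,4-(ethylenedioxy)-10-methyldecal-8-en-7-one
Conditions: Me3SiOCH2CH2OSiMe3 (1.2 equiv), Me3SiOSO2CF3 (5 mol %), CH2Cl2, −78 → −20 °C
Reagents that add atoms: 1,2-bis(trimethylsilyloxy)ethane, C[Si](C)(C)OCCO[Si](C)(C)C
Why: Noyori ketalisation under aprotic Lewis-acid catalysis at low temperature should protect the saturated C4 ketone in preference to the conjugated C7 ketone, as is usual for such enediones, and locks the C5 configuration because C5 is no longer next to a carbonyl; no new stereocentre.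

Step 6
Reactants: 7 (5R,10R)-4,4-(ethylenedioxy)-10-methyldecal-8-en-7-one
Product: 9 (5R,10R)-4,4-(ethylenedioxy)-10-methyldecala-6,8-dien-7-yl trifluoromethanesulfonate, via lithium dienolate 8 (not isolated)
Conditions: LiN(iPr)2, THF, −78 °C; then PhNTf2, −78 → 0 °C
Reagents that add atoms: N-phenylbis(trifluoromethanesulfonimide), O=S(=O)(N(c1ccccc1)S(=O)(=O)C(F)(F)F)C(F)(F)F; lithium diisopropylamide, [Li+].CC(C)[N-]C(C)C (lithium of 8)
Why: Kinetic deprotonation of the enone can take place only at C6, since C8 is vinylic and C10 quaternary, and O-sulfonylation of the cross-conjugated dienolate (enol triflate formation) fixes the C6=C7 double bond where the later C7–C11 and C6–O bonds are needed; C5 and C10 are not touched.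

Step 7
Reactants: 9 (5R,10R)-4,4-(ethylenedioxy)-10-methyldecala-6,8-dien-7-yl trifluoromethanesulfonate
Product: 10 (5R,10R)-4,4-(ethylenedioxy)-7-isopropyl-10-methyldecala-6,8-diene
Conditions: i-PrMgCl (1.5 equiv), Fe(acac)3 (5 mol %), THF/N-methylpyrrolidone, −30 °C
Reagents that add atoms: isopropylmagnesium chloride, CC(C)[Mg]Cl
Why: Iron-catalysed Kumada-type cross-coupling of an alkenyl triflate with a secondary alkyl Grignard reagent should replace the triflate by isopropyl at low temperature, faster than the Grignard reagent attacks the ketal; no stereocentre is formed.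

Step 8
Reactants: 10 (5R,10R)-4,4-(ethylenedioxy)-7-isopropyl-10-methyldecala-6,8-diene
Product: 11 (5R,10R)-4,4-(ethylenedioxy)-7-isopropyl-10-methyldecal-6-ene
Conditions: 2-nitrobenzenesulfonylhydrazide, Et3N, CH2Cl2, 23 °C
Reagents that add atoms: none
Why: Diimide released from the sulfonylhydrazide transfers two hydrogens in a concerted syn manner and reacts far faster with the cis-disubstituted C8=C9 bond than with the trisubstituted, isopropyl-bearing C6=C7 bond, so this chemoselective diimide reduction should leave the single trisubstituted alkene; no stereocentre is formed.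

Step 9
Reactants: 11 (5R,10R)-4,4-(ethylenedioxy)-7-isopropyl-10-methyldecal-6-ene
Product: 13 (5S,6S,7S,10R)-4,4-(ethylenedioxy)-7-isopropyl-10-methyldecalin-6-ol, via C6 alkylborane 12 (not isolated)
Conditions: BH3·THF, THF, 0 → 23 °C; then NaOH, H2O2, H2O, 0 °C
Reagents that add atoms: hydrogen peroxide, OO; borane–tetrahydrofuran, B.C1CCOC1 (boron of 12)
Why: In this Brown hydroboration–oxidation boron goes to the less substituted C6 and hydrogen to C7 in a syn addition on the α face, because the axial C14 methyl (1,3 to C6) shields the β face of the trans-fused ring B, and oxidation with retention should give the 6α-hydroxyl and the 7α-hydrogen (7β-isopropyl), both substituents equatorial.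

Step 10
Reactants: 13 (5S,6S,7S,10R)-4,4-(ethylenedioxy)-7-isopropyl-10-methyldecalin-6-ol
Product: 14 (5S,6S,7S,10R)-6-hydroxy-7-isopropyl-10-methyldecalin-4-one
Conditions: 1 M HCl, THF, 23 °C
Reagents that add atoms: water, O
Why: Acid hydrolysis of the dioxolane (acetal cleavage) frees the C4 ketone, β-elimination being disfavoured because the equatorial C6–O bond lies close to the nodal plane of the C4 enol, and the trans-fused isomer with all ring-B substituents equatorial and a 6-OH to C4=O hydrogen bond should remain the stable form at the now enolisable C5.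

Step 11
Reactants: 14 (5S,6S,7S,10R)-6-hydroxy-7-isopropyl-10-methyldecalin-4-one
Product: 15 (5S,6S,7S,10R)-eudesm-4(15)-en-6-ol
Conditions: Zn, CH2Br2, TiCl4, THF, 5 °C (reagent aged); then 14, CH2Cl2, 23 °C
Reagents that add atoms: dibromomethane, BrCBr
Why: Takai–Lombardo methylenation uses a non-basic zinc/titanium methylene reagent that converts hindered, enolisable ketones into methylene compounds without epimerisation, retro-aldol cleavage or β-elimination and tolerates a free hydroxyl, so C5 and C6 should be kept.

Step 12
Reactants: 16 p-coumaric acid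
Product: 18 (E)-3-[4-(tert-butyldimethylsilyloxy)phenyl]prop-2-enoic acid, via silyl ester silyl ether 17 (not isolated)
Conditions: t-BuMe2SiCl (2.2 equiv), imidazole, DMF, 23 °C; then AcOH/THF/H2O, 23 °C
Reagents that add atoms: tert-butyldimethylsilyl chloride, CC(C)(C)[Si](C)(C)Cl
Why: Silylation of both acidic hydroxyls followed by selective hydrolysis of the much more labile silyl ester masks the phenol, so that it cannot compete as a nucleophile in the esterification, and leaves the E alkene untouched.

Step 13
Reactants: 15 (5S,6S,7S,10R)-eudesm-4(15)-en-6-ol; 18 (E)-3-[4-(tert-butyldimethylsilyloxy)phenyl]prop-2-enoic acid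
Product: 19 (5S,6S,7S,10R)-eudesm-4(15)-en-6-yl (E)-3-[4-(tert-butyldimethylsilyloxy)phenyl]prop-2-enoate
Conditions: N,N'-dicyclohexylcarbodiimide, 4-(dimethylamino)pyridine (1 equiv), CH2Cl2, 23 → 40 °C
Reagents that add atoms: none
Why: In this Steglich esterification the acylpyridinium ion derived from the O-acylisourea acylates the hindered equatorial 6-hydroxyl at oxygen, so the C6 configuration is retained and the E geometry of the cinnamoyl unit is unchanged.

Step 14
Reactants: 19 (5S,6S,7S,10R)-eudesm-4(15)-en-6-yl (E)-3-[4-(tert-butyldimethylsilyloxy)phenyl]prop-2-enoate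
Product: 20 (5S,6S,7S,10R)-eudesm-4(15)-en-6-yl (E)-3-(4-hydroxyphenyl)prop-2-enoate
Conditions: Bu4NF, AcOH, THF, 0 °C
Reagents that add atoms: none
Why: Fluoride-induced desilylation of the aryl silyl ether, buffered with acetic acid so that neither phenoxide nor basic fluoride attacks the ester, should release the phenol and leave the four stereocentres and both alkenes as they are.

**Compound list**

1 | p-cresol | Cc1ccc(O)cc1 | starting material
2 | allyltrimethylsilane | C=CC[Si](C)(C)C | starting material
3 | 4-allyl-4-methylcyclohexa-2,5-dien-1-one | C=CCC1(C)C=CC(=O)C=C1 | intermediate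
4 | 4-(1-methyl-4-oxocyclohexa-2,5-dien-1-yl)butanal | O=CCCCC1(C)C=CC(=O)C=C1 | intermediate
5 | (5S,10R)-10-methyldecal-8-ene-4,7-dione, cis-fused | O=C1CCC[C@]2(C)C=CC(=O)C[C@H]12 | intermediate
6 | (5R,10R)-10-methyldecal-8-ene-4,7-dione, trans-fused | O=C1CCC[C@]2(C)C=CC(=O)C[C@@H]12 | intermediate
7 | (5R,10R)-4,4-(ethylenedioxy)-10-methyldecal-8-en-7-one | O1CCOC12CCC[C@]3(C)C=CC(=O)C[C@@H]23 | intermediate
8 | lithium cross-conjugated dienolate of 7 (C6=C7–OLi) | O1CCOC12CCC[C@]3(C)C=CC([O-])=C[C@@H]23.[Li+] | intermediate
9 | (5R,10R)-4,4-(ethylenedioxy)-10-methyldecala-6,8-dien-7-yl trifluoromethanesulfonate | O1CCOC12CCC[C@]3(C)C=CC(OS(=O)(=O)C(F)(F)F)=C[C@@H]23 | intermediate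
10 | (5R,10R)-4,4-(ethylenedioxy)-7-isopropyl-10-methyldecala-6,8-diene | O1CCOC12CCC[C@]3(C)C=CC(C(C)C)=C[C@@H]23 | intermediate
11 | (5R,10R)-4,4-(ethylenedioxy)-7-isopropyl-10-methyldecal-6-ene | O1CCOC12CCC[C@]3(C)CCC(C(C)C)=C[C@@H]23 | intermediate
12 | C6 alkylborane from 11 (6α-BH2, 7β-isopropyl, trans-fused) | O1CCOC12CCC[C@]3(C)CC[C@@H](C(C)C)[C@H](B)[C@@H]23 | intermediate
13 | (5S,6S,7S,10R)-4,4-(ethylenedioxy)-7-isopropyl-10-methyldecalin-6-ol | O1CCOC12CCC[C@]3(C)CC[C@@H](C(C)C)[C@H](O)[C@@H]23 | intermediate
14 | (5S,6S,7S,10R)-6-hydroxy-7-isopropyl-10-methyldecalin-4-one | O=C1CCC[C@]2(C)CC[C@@H](C(C)C)[C@H](O)[C@@H]12 | intermediate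
15 | (5S,6S,7S,10R)-eudesm-4(15)-en-6-ol | C=C1CCC[C@]2(C)CC[C@@H](C(C)C)[C@H](O)[C@@H]12 | intermediate
16 | p-coumaric acid | O=C(O)/C=C/c1ccc(O)cc1 | starting material
17 | tert-butyldimethylsilyl (E)-3-[4-(tert-butyldimethylsilyloxy)phenyl]prop-2-enoate | CC(C)(C)[Si](C)(C)OC(=O)/C=C/c1ccc(O[Si](C)(C)C(C)(C)C)cc1 | intermediate
18 | (E)-3-[4-(tert-butyldimethylsilyloxy)phenyl]prop-2-enoic acid | O=C(O)/C=C/c1ccc(O[Si](C)(C)C(C)(C)C)cc1 | intermediate
19 | (5S,6S,7S,10R)-eudesm-4(15)-en-6-yl (E)-3-[4-(tert-butyldimethylsilyloxy)phenyl]prop-2-enoate | C=C1CCC[C@]2(C)CC[C@@H](C(C)C)[C@H](OC(=O)/C=C/c3ccc(O[Si](C)(C)C(C)(C)C)cc3)[C@@H]12 | intermediate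
20 | (5S,6S,7S,10R)-eudesm-4(15)-en-6-yl (E)-3-(4-hydroxyphenyl)prop-2-enoate | C=C1CCC[C@]2(C)CC[C@@H](C(C)C)[C@H](OC(=O)/C=C/c3ccc(O)cc3)[C@@H]12 | target

**Step count and risks**

Total step count: 14. Longest linear sequence: 13 steps (steps 1–11, 13 and 14; step 12 is a one-step side branch).

Steps most likely to fail:

Step 3. The six-membered closure may be slower than the five-membered closures on which this reaction type rests. Self-aldol and benzoin-type oligomerisation of the enolisable aldehyde could then take over, or the two enone arms could be told apart poorly. The fallback sets out from 4 and comes back at 5; it changes the acyl anion equivalent from the catalytic enaminol to a nitronate.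
- Compound 4 is condensed with NH2OH·HCl and NaOAc to 4-(1-methyl-4-oxocyclohexa-2,5-dien-1-yl)butanal oxime F1.
- NaBO3·4H2O in AcOH oxidises it to 4-methyl-4-(4-nitrobutyl)cyclohexa-2,5-dien-1-one F2.
- The bifunctional [3,5-bis(trifluoromethyl)phenyl]thiourea catalyst from 9-amino-9-deoxyepiquinine or 9-amino-9-deoxyepiquinidine (whichever pseudoenantiomer gives the C10 configuration of 5) brings about a desymmetrising intramolecular nitro-Michael addition. It forms the same C4–C5 bond in the same 6-exo mode and gives cis-fused 10-methyl-4-nitrodecal-8-en-7-one F3 (C4 epimers are of no consequence).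
- A Nef reaction of its nitronate (KOt-Bu, then dimethyldioxirane in acetone) turns C4 into the ketone and returns to 5.

Step 4. The equilibrium between the two ring fusions may lie on the cis side, as it can for 1-decalones that carry an angular methyl group, so that separation and recycling become inefficient. The fallback sets out from 5 and comes back at 13; C5 is erased and then set kinetically together with C6.
- Compound 5 is ketalised under the conditions of step 5 to the cis-fused C4 ethylene ketal F4.
- LiN(iPr)2 and Me3SiCl give the trimethylsilyl dienol ether F5, which Pd(OAc)2 in MeCN (Saegusa–Ito oxidation) turns into the cross-conjugated 5,8-dien-7-one F6, in which C5 is no longer a stereocentre.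
- H2 with RhCl(PPh3)3 reduces only the disubstituted C8=C9 bond and gives the 5-en-7-one F7.
- i-PrMgCl with CeCl3 adds to the C7 carbonyl and gives the tertiary allylic alcohol F8.
- BH3·THF followed by NaOH/H2O2 delivers hydrogen to C5 and boron to C6 on the α face, away from C14 as with 5-ene steroids, and gives the trans-fused 6α,7-diol F9.
- 1,1'-Thiocarbonyldiimidazole closes the cyclic thiocarbonate F10.
- Bu3SnH with 2,2'-azobis(2-methylpropionitrile) cleaves the tertiary C7–O bond, and the C7 radical should take up hydrogen axially on the α face, giving the tributylstannyl thiolcarbonate F11.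
- NaOH in MeOH converts F11 into 13.

Step 1. The oxidised phenol may be captured at an ortho carbon, or by acetate or the solvent, instead of by the silane at the para carbon. The fallback sets out from commercial 2-methylpent-4-enal and but-3-en-2-one in place of 1 and 2 and comes back at 3.
- Acid-catalysed Robinson annulation (H2SO4 cat., PhMe, reflux with removal of water) gives 4-allyl-4-methylcyclohex-2-en-1-one F12.
- Dehydrogenation with 2,3-dichloro-5,6-dicyano-1,4-benzoquinone in dioxane at reflux gives 3.

Further compounds
F1 | step 3 | 4-(1-methyl-4-oxocyclohexa-2,5-dien-1-yl)butanal oxime | ON=CCCCC1(C)C=CC(=O)C=C1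
F2 | step 3 | 4-methyl-4-(4-nitrobutyl)cyclohexa-2,5-dien-1-one | O=[N+]([O-])CCCCC1(C)C=CC(=O)C=C1
F3 | step 3 | cis-fused 10-methyl-4-nitrodecal-8-en-7-one (H5 and C14 β, C4 epimers) | O=[N+]([O-])C1CCC[C@]2(C)C=CC(=O)C[C@H]12
F4 | step 4 | cis-fused 4,4-(ethylenedioxy)-10-methyldecal-8-en-7-one (C5 epimer of 7) | O1CCOC12CCC[C@]3(C)C=CC(=O)C[C@H]23
F5 | step 4 | trimethylsilyl dienol ether of F4 (C6=C7–OSiMe3) | O1CCOC12CCC[C@]3(C)C=CC(O[Si](C)(C)C)=C[C@H]23
F6 | step 4 | (10R)-4,4-(ethylenedioxy)-10-methyldecala-5,8-dien-7-one | O1CCOC12CCC[C@]3(C)C=CC(=O)C=C23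
F7 | step 4 | (10R)-4,4-(ethylenedioxy)-10-methyldecal-5-en-7-one | O1CCOC12CCC[C@]3(C)CCC(=O)C=C23
F8 | step 4 | (10R)-4,4-(ethylenedioxy)-7-isopropyl-10-methyldecal-5-en-7-ol (C7 epimers) | O1CCOC12CCC[C@]3(C)CCC(O)(C(C)C)C=C23
F9 | step 4 | trans-fused 4,4-(ethylenedioxy)-7-isopropyl-10-methyldecalin-6α,7-diol (H5 α) | O1CCOC12CCC[C@]3(C)CCC(O)(C(C)C)[C@H](O)[C@@H]23
F10 | step 4 | cyclic 6,7-thiocarbonate of F9 | O1CCOC12CCC[C@]3(C)CCC4(C(C)C)OC(=S)O[C@@H]4[C@@H]23
F11 | step 4 | O-6 (tributylstannylthio)carbonyl derivative of 13 | O1CCOC12CCC[C@]3(C)CC[C@@H](C(C)C)[C@H](OC(=O)S[Sn](CCCC)(CCCC)CCCC)[C@@H]23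
F12 | step 1 | 4-allyl-4-methylcyclohex-2-en-1-one (racemic) | C=CCC1(C)CCC(=O)C=C1
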